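**Retrosynthetic overview**

1. The isobutyrate and the C9 acetate go on last; the C6(CH3)=C7–C8=O enone is unmasked by a Stork–Danheiser transposition of a C6-oxo/C8-methoxy vinylogous ester, and the isopropenyl group by Wittig methylenation of a C3 acetyl group.
2. Key disconnection: the cyclopentane bonds C1–C2 and C3–C4 are cut together (Prins–pinacol retron), leading back to a cyclohexenone whose quaternary carbon carries a lactol-masked formyl group and a CH2–C(OH)(CH3)–CH=CH2 arm.
3. Enabling feature: in the five-membered ring the oxygen-bearing C1 and the isopropenyl-bearing C3 (isopropenyl = masked acetyl) stand 1,3, a 3-acylcyclopentan-1-ol pattern, and C1 and C4 both hang from the quaternary spiro carbon C5, which is flanked by the carbonyl carbon C6 and the methyl-bearing C10 of the six-membered ring.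
4. The quaternary carbon comes from alkylation of a cyclic vinylogous β-keto ester with chloroacetone anti to the C10 methyl group, then vinyl Grignard addition with lactonisation and half-reduction.
5. Ring order: six-membered ring first (Dieckmann condensation on bought methyl hydrogen (R)-3-methylglutarate, the only stereocentre bought), five-membered ring second in the key step; C5, C1, C3 and C9 are relayed from C10 by substrate control.

Key step: step 8

Remark: locants are those of spiro[4.5]decane (C1–C4 cyclopentane, C5 spiro carbon, C6–C10 cyclohexane), and methyl hydrogen (R)-3-methylglutarate is assumed to be bought as a single enantiomer.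

Step 1
Reactants: 1 methyl hydrogen (R)-3-methylglutarate [(3R)-5-methoxy-3-methyl-5-oxopentanoic acid]
Product: 2 (3R)-4-acetyl-5-methoxy-3-methyl-5-oxopentanoic acid (C4 epimers)
Conditions: LiN(i-Pr)2 (LDA, 2.2 equiv), THF, −78 °C; MeC(O)N(OMe)Me, −78 → 0 °C; aq. HCl
Reagents that add atoms: N-methoxy-N-methylacetamide, CC(=O)N(C)OC
Why: The carboxylate/ester-enolate dianion (deprotonation α to the ester, not α to the carboxylate) should undergo Claisen-type C-acylation by the Weinreb amide, whose stable tetrahedral adduct prevents a second addition; the bought stereocentre is not enolisable and the new α-centre is redefined in step 5.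

Step 2
Reactants: 2 (3R)-4-acetyl-5-methoxy-3-methyl-5-oxopentanoic acid
Product: 3 dimethyl (3R)-2-acetyl-3-methylpentanedioate (C2 epimers)
Conditions: MeOH, H2SO4 (cat.), 40 °C
Reagents that add atoms: methanol, CO
Why: Fischer esterification of the free acid should proceed without touching the β-keto ester or the stereocentre.

Step 3
Reactants: 3 dimethyl (3R)-2-acetyl-3-methylpentanedioate
Product: 4 methyl (6R)-6-methyl-2,4-dioxocyclohexane-1-carboxylate (C1 epimers, enol forms)
Conditions: NaOMe (1.2 equiv), MeOH, reflux; aq. HCl, 0 °C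
Reagents that add atoms: none
Why: Dieckmann-type intramolecular Claisen condensation, in which the acetyl methyl carbanion attacks the remote ester (6-exo-trig) and the product is drained as its vinylogous-acid enolate; C6 has no acidic hydrogen and the deprotonated acetoacetate unit cannot leave by retro-Michael fragmentation, so the stereocentre should survive.

Step 4
Reactants: 4 methyl (6R)-6-methyl-2,4-dioxocyclohexane-1-carboxylate
Product: 5 methyl (6R)-4-methoxy-6-methyl-2-oxocyclohex-3-ene-1-carboxylate (C1 epimers)
Conditions: HC(OMe)3, MeOH, TsOH (cat.), rt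
Reagents that add atoms: trimethyl orthoformate, COC(OC)OC
Why: Acid-catalysed enol ether formation (vinylogous ester synthesis) is expected at the unhindered C4 carbonyl remote from the ester, which keeps the C2 ketone as a β-keto ester and, because the ester differentiates the two carbonyl groups, keeps the molecule chiral.

Step 5
Reactants: 5 methyl (6R)-4-methoxy-6-methyl-2-oxocyclohex-3-ene-1-carboxylate
Product: 6 methyl (1R,6R)-4-methoxy-6-methyl-2-oxo-1-(2-oxopropyl)cyclohex-3-ene-1-carboxylate
Conditions: ClCH2C(O)CH3, K2CO3, NaI (cat.), acetone, reflux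
Reagents that add atoms: chloroacetone, CC(=O)CCl
Why: C-alkylation of the β-keto ester enolate, in which the electrophile should enter anti to the adjacent pseudo-axial C6 methyl group, sets the quaternary centre with the acetonyl arm trans and the ester cis to that methyl group.

Step 6
Reactants: 6 methyl (1R,6R)-4-methoxy-6-methyl-2-oxo-1-(2-oxopropyl)cyclohex-3-ene-1-carboxylate
Product: 8 (5R,10R)-3-ethenyl-8-methoxy-3,10-dimethyl-2-oxaspiro[4.5]dec-7-ene-1,6-dione (C3 epimers), via hydroxy ester 7 (not isolated)
Conditions: CH2=CHMgBr (1.2 equiv), THF, −78 °C → rt; H2O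
Reagents that add atoms: vinylmagnesium bromide, C=C[Mg]Br
Why: Chemoselective Grignard 1,2-addition to the methyl ketone (the vinylogous ester carbonyl and the neopentyl ester are far less electrophilic at low temperature) is followed by lactonisation of the tertiary alkoxide onto the neighbouring ester (5-exo-trig acyl substitution); the new carbinol centre is uncontrolled but is destroyed in step 8.

Step 7
Reactants: 8 (5R,10R)-3-ethenyl-8-methoxy-3,10-dimethyl-2-oxaspiro[4.5]dec-7-ene-1,6-dione
Product: 9 (5S,10R)-3-ethenyl-1-hydroxy-8-methoxy-3,10-dimethyl-2-oxaspiro[4.5]dec-7-en-6-one (C1 and C3 epimers)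
Conditions: i-Bu2AlH (1.1 equiv), CH2Cl2, −78 °C; H2O work-up
Reagents that add atoms: none
Why: Partial reduction of a lactone to the lactol by i-Bu2AlH at −78 °C (stable aluminium hemiacetal) should be selective because the lactone is the more electrophilic of the two carbonyl groups on the quaternary carbon, the vinylogous ester being a poor hydride acceptor at this temperature.

Step 8
Reactants: 9 (5S,10R)-3-ethenyl-1-hydroxy-8-methoxy-3,10-dimethyl-2-oxaspiro[4.5]dec-7-en-6-one
Product: 11 (1R,3S,5S,10R)-3-acetyl-1-hydroxy-8-methoxy-10-methylspiro[4.5]dec-7-en-6-one, via hydroxy aldehyde 10 (not isolated)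
Conditions: BF3·OEt2 (2.5 equiv), CH2Cl2, −78 → −20 °C
Reagents that add atoms: none
Why: BF3 opens lactol 9 to the BF3-bound ring-chain tautomer 10; the terminal carbon of the vinyl group attacks the formyl carbon through a six-membered chair (Prins cyclization) and, as positive charge builds on the internal vinyl carbon, the ring CH2–C(OH) bond migrates to it (pinacol shift), so that C1–C2 and C3–C4 are made in one event and the carbinol carbon is expelled from the ring as the acetyl group. The closest known reaction type is the pinacol-terminated Prins cyclization (Prins–pinacol reaction), used for ring-enlarging carbocycle annulations and, in this same ring-contracting topology, for 3-acyltetrahydrofurans from allylic diols and aldehydes. The only ring closed is the cyclopentane, by 6-endo-trig cation–olefin closure to a cyclohexyl cation followed by contraction through the 1,2-alkyl shift. Both new stereocentres come from the chair: the quaternary carbon places its smaller sp2 branch (ring carbonyl carbon C6) axial and C10 equatorial, which puts the acetyl group on C3 cis to C6, and under the non-chelating Lewis acid the BF3-bound formyl oxygen sits axial, anti to the C6=O dipole, which puts the C1 oxygen trans to the acetyl group and cis to C10. The step needs initiation at the aldehyde only and migration of the ring CH2 instead of the methyl group; the first is secured by the poor electrophilicity of the vinylogous ester and by the carbinol oxygen being tied up as a BF3 alkoxide, the second by the alignment of the ring bond with the developing empty orbital in the chair and by the higher migratory aptitude of a primary alkyl group. Because the carbinol and anomeric centres of 9 become sp2, all four diastereomers of 9 should converge on 11.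

Step 9
Reactants: 11 (1R,3S,5S,10R)-3-acetyl-1-hydroxy-8-methoxy-10-methylspiro[4.5]dec-7-en-6-one
Product: 12 (1R,3S,5S,10R)-3-acetyl-8-methoxy-10-methyl-1-(triethylsilyloxy)spiro[4.5]dec-7-en-6-one
Conditions: Et3SiOTf, 2,6-lutidine, CH2Cl2, −78 °C
Reagents that add atoms: triethylsilyl trifluoromethanesulfonate, CC[Si](CC)(CC)OS(=O)(=O)C(F)(F)F
Why: Silyl triflate/lutidine silylation of the hindered secondary alcohol masks the C1 hydroxyl, so that no β-alkoxide of the C6 ketone can form and retro-aldol opening of the cyclopentane (which would erase C1 and C5) is excluded in the basic steps 10 and 11.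

Step 10
Reactants: 12 (1R,3S,5S,10R)-3-acetyl-8-methoxy-10-methyl-1-(triethylsilyloxy)spiro[4.5]dec-7-en-6-one
Product: 13 (1R,3S,5S,10R)-8-methoxy-10-methyl-3-(prop-1-en-2-yl)-1-(triethylsilyloxy)spiro[4.5]dec-7-en-6-one
Conditions: Ph3PCH3Br, KOt-Bu, THF, 0 °C
Reagents that add atoms: methyltriphenylphosphonium bromide, C[P+](c1ccccc1)(c1ccccc1)c1ccccc1.[Br-]
Why: Wittig methylenation of the methyl ketone (the vinylogous ester carbonyl does not react with the ylide) should deliver the isopropenyl group, and with pre-formed ylide at 0 °C olefination is expected to outrun enolisation, so that C3 keeps its configuration.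

Step 11
Reactants: 13 (1R,3S,5S,10R)-8-methoxy-10-methyl-3-(prop-1-en-2-yl)-1-(triethylsilyloxy)spiro[4.5]dec-7-en-6-one
Product: 15 (1R,3S,5R,10R)-1-hydroxy-6,10-dimethyl-3-(prop-1-en-2-yl)spiro[4.5]dec-6-en-8-one, via tertiary carbinol 14 (not isolated)
Conditions: MeLi, Et2O/THF, −78 → 0 °C; 1 M HCl, THF, rt
Reagents that add atoms: methyllithium, [Li]C; water, O
Why: Stork–Danheiser transposition, in which 1,2-addition of MeLi to the vinylogous ester carbonyl and acid hydrolysis of the resulting β-hydroxy enol ether (loss of methanol) should give the transposed 3-methyl enone while the same acid removes the triethylsilyl group; no stereocentre of the final skeleton is touched and the transient C6 carbinol centre disappears.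

Step 12
Reactants: 15 (1R,3S,5R,10R)-1-hydroxy-6,10-dimethyl-3-(prop-1-en-2-yl)spiro[4.5]dec-6-en-8-one
Product: 16 (1R,3S,5R,10R)-6,10-dimethyl-8-oxo-3-(prop-1-en-2-yl)spiro[4.5]dec-6-en-1-yl 2-methylpropanoate
Conditions: (i-PrCO)2O, DMAP (cat.), pyridine, rt
Reagents that add atoms: isobutyric anhydride, CC(C)C(=O)OC(=O)C(C)C
Why: DMAP-catalysed acylation of the neopentyl-type secondary alcohol should proceed with retention at C1.

Step 13
Reactants: 16 (1R,3S,5R,10R)-6,10-dimethyl-8-oxo-3-(prop-1-en-2-yl)spiro[4.5]dec-6-en-1-yl 2-methylpropanoate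
Product: 17 (1R,3S,5R,9R,10S)-9-acetoxy-6,10-dimethyl-8-oxo-3-(prop-1-en-2-yl)spiro[4.5]dec-6-en-1-yl 2-methylpropanoate (CNP0229299.1)
Conditions: Mn(OAc)3·2H2O (3 equiv), benzene, reflux (Dean–Stark)
Reagents that add atoms: manganese triacetate, CC(=O)[O-].CC(=O)[O-].CC(=O)[O-].[Mn+3]
Why: α'-Acetoxylation of an enone with Mn(OAc)3 (enolate of trivalent manganese, α-keto radical, acetate ligand transfer) is selective for the α'-methylene C9, and acetate should enter trans to the adjacent C10 methyl group (less hindered face and the equatorial epimer), the isopropenyl group and both esters being expected to survive as in acetoxylations of isopropenyl-bearing terpenoid enones.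

**Compound list**

1 | methyl hydrogen (R)-3-methylglutarate, (3R)-5-methoxy-3-methyl-5-oxopentanoic acid | OC(=O)C[C@H](CC(=O)OC)C | starting material
2 | (3R)-4-acetyl-5-methoxy-3-methyl-5-oxopentanoic acid (C4 epimers) | OC(=O)C[C@H](C(C(C)=O)C(=O)OC)C | intermediate
3 | dimethyl (3R)-2-acetyl-3-methylpentanedioate (C2 epimers) | COC(=O)C[C@H](C(C(C)=O)C(=O)OC)C | intermediate
4 | methyl (6R)-6-methyl-2,4-dioxocyclohexane-1-carboxylate (C1 epimers, enol forms) | O=C1C[C@@H](C)C(C(=O)OC)C(=O)C1 | intermediate
5 | methyl (6R)-4-methoxy-6-methyl-2-oxocyclohex-3-ene-1-carboxylate (C1 epimers) | COC1=CC(=O)C(C(=O)OC)[C@H](C)C1 | intermediate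
6 | methyl (1R,6R)-4-methoxy-6-methyl-2-oxo-1-(2-oxopropyl)cyclohex-3-ene-1-carboxylate | COC1=CC(=O)[C@](CC(C)=O)(C(=O)OC)[C@H](C)C1 | intermediate
7 | methyl (1R,6R)-1-(2-hydroxy-2-methylbut-3-en-1-yl)-4-methoxy-6-methyl-2-oxocyclohex-3-ene-1-carboxylate (bromomagnesium alkoxide, carbinol epimers; not isolated) | COC1=CC(=O)[C@](CC(C)(O)C=C)(C(=O)OC)[C@H](C)C1 | intermediate
8 | (5R,10R)-3-ethenyl-8-methoxy-3,10-dimethyl-2-oxaspiro[4.5]dec-7-ene-1,6-dione (C3 epimers) | COC1=CC(=O)[C@@]2(CC(C)(C=C)OC2=O)[C@H](C)C1 | intermediate
9 | (5S,10R)-3-ethenyl-1-hydroxy-8-methoxy-3,10-dimethyl-2-oxaspiro[4.5]dec-7-en-6-one (C1 and C3 epimers) | COC1=CC(=O)[C@@]2(CC(C)(C=C)OC2O)[C@H](C)C1 | intermediate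
10 | (1S,6R)-1-(2-hydroxy-2-methylbut-3-en-1-yl)-4-methoxy-6-methyl-2-oxocyclohex-3-ene-1-carbaldehyde (ring-opened tautomer of 9, BF3-bound; not isolated) | COC1=CC(=O)[C@@](C=O)(CC(C)(O)C=C)[C@H](C)C1 | intermediate
11 | (1R,3S,5S,10R)-3-acetyl-1-hydroxy-8-methoxy-10-methylspiro[4.5]dec-7-en-6-one | CC(=O)[C@@H]1C[C@@H](O)[C@@]2(C1)C(=O)C=C(OC)C[C@H]2C | intermediate
12 | (1R,3S,5S,10R)-3-acetyl-8-methoxy-10-methyl-1-(triethylsilyloxy)spiro[4.5]dec-7-en-6-one | CC(=O)[C@@H]1C[C@@H](O[Si](CC)(CC)CC)[C@@]2(C1)C(=O)C=C(OC)C[C@H]2C | intermediate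
13 | (1R,3S,5S,10R)-8-methoxy-10-methyl-3-(prop-1-en-2-yl)-1-(triethylsilyloxy)spiro[4.5]dec-7-en-6-one | C=C(C)[C@@H]1C[C@@H](O[Si](CC)(CC)CC)[C@@]2(C1)C(=O)C=C(OC)C[C@H]2C | intermediate
14 | (1R,3S,5S,10R)-8-methoxy-6,10-dimethyl-3-(prop-1-en-2-yl)-1-(triethylsilyloxy)spiro[4.5]dec-7-en-6-ol (lithium alkoxide, C6 epimers; not isolated) | C=C(C)[C@@H]1C[C@@H](O[Si](CC)(CC)CC)[C@@]2(C1)C(C)(O)C=C(OC)C[C@H]2C | intermediate
15 | (1R,3S,5R,10R)-1-hydroxy-6,10-dimethyl-3-(prop-1-en-2-yl)spiro[4.5]dec-6-en-8-one | C=C(C)[C@@H]1C[C@@H](O)[C@@]2(C1)C(C)=CC(=O)C[C@H]2C | intermediate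
16 | (1R,3S,5R,10R)-6,10-dimethyl-8-oxo-3-(prop-1-en-2-yl)spiro[4.5]dec-6-en-1-yl 2-methylpropanoate | C=C(C)[C@@H]1C[C@@H](OC(=O)C(C)C)[C@@]2(C1)C(C)=CC(=O)C[C@H]2C | intermediate
17 | (1R,3S,5R,9R,10S)-9-acetoxy-6,10-dimethyl-8-oxo-3-(prop-1-en-2-yl)spiro[4.5]dec-6-en-1-yl 2-methylpropanoate | C=C(C)[C@@H]1C[C@@H](OC(=O)C(C)C)[C@@]2(C1)C(C)=CC(=O)[C@H](OC(C)=O)[C@H]2C | target

Total step count: 13. Longest linear sequence: 13 steps (1 to 17).

**Steps most likely to fail**

Step 8. The lactol may ionise to its cyclic oxocarbenium ion and be captured by the tethered vinyl group through a bridged pathway that scrambles C3. Closure onto the unactivated vinyl group may also be slow, or the formyl face may be attacked with poor selectivity. The fallback sets out from lactol 9 and replaces the lactol by an acyclic, silyl-protected substrate. NaBH4 (MeOH, 0 °C) should reduce the open-chain tautomer but not the vinylogous ester and give the diol F1. Et3SiOTf with 2,6-lutidine should give the bis(triethylsilyl) ether F2. Swern oxidation ((COCl)2, DMSO, Et3N), which oxidises a primary triethylsilyl ether directly, should give the aldehyde F3 with the tertiary carbinol still silylated. This substrate cannot form a lactol-derived oxocarbenium ion, and BF3·OEt2 (CH2Cl2, −78 °C) should carry it through the same Prins–pinacol sequence to 11, where the route is rejoined.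

Step 7. Hydride may also attack the vinylogous ester carbonyl, or the lactol may be over-reduced. The fallback sets out from lactone 8 and swaps kinetic discrimination for temporary protection. LiN(i-Pr)2 (1.1 equiv, THF, −78 °C) should remove a C9 proton (C5 is quaternary and the lactone has no α-hydrogen) and give the lithium dienolate F4, in which the ring carbonyl is masked against hydride. i-Bu2AlH should then reduce only the lactone, and aqueous work-up should reprotonate the dienolate to the vinylogous ester, giving 9.

Step 13. Acetate transfer to the α-keto radical may show poor facial selectivity, or the oxidant may attack the isopropenyl group. The fallback sets out from 16 and replaces the radical acetoxylation by enolate hydroxylation and acetylation. LiN(SiMe3)2 (THF, −78 °C) should form the kinetic C9 enolate, the hindered isobutyrate α-hydrogen being much less acidic. 2-(Phenylsulfonyl)-3-phenyloxaziridine should hydroxylate it from the face opposite the C10 methyl group to give the α'-hydroxy ketone F5. Ac2O with DMAP in pyridine should acetylate F5 to 17.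

**Further compounds**

F1 | step 8 | (5R,6S)-6-(hydroxymethyl)-6-(2-hydroxy-2-methylbut-3-en-1-yl)-3-methoxy-5-methylcyclohex-2-en-1-one (carbinol epimers) | COC1=CC(=O)[C@@](CO)(CC(C)(O)C=C)[C@H](C)C1
F2 | step 8 | (5R,6S)-3-methoxy-5-methyl-6-[2-methyl-2-(triethylsilyloxy)but-3-en-1-yl]-6-[(triethylsilyloxy)methyl]cyclohex-2-en-1-one | COC1=CC(=O)[C@@](CO[Si](CC)(CC)CC)(CC(C)(O[Si](CC)(CC)CC)C=C)[C@H](C)C1
F3 | step 8 | (1S,6R)-4-methoxy-6-methyl-1-[2-methyl-2-(triethylsilyloxy)but-3-en-1-yl]-2-oxocyclohex-3-ene-1-carbaldehyde | COC1=CC(=O)[C@@](C=O)(CC(C)(O[Si](CC)(CC)CC)C=C)[C@H](C)C1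
F4 | step 7 | lithium dienolate of 8 (deprotonated at C9) | COC1=C[C@@H](C)[C@]2(CC(C)(C=C)OC2=O)C([O-])=C1.[Li+]
F5 | step 13 | (1R,3S,5R,9R,10S)-9-hydroxy-6,10-dimethyl-8-oxo-3-(prop-1-en-2-yl)spiro[4.5]dec-6-en-1-yl 2-methylpropanoate | C=C(C)[C@@H]1C[C@@H](OC(=O)C(C)C)[C@@]2(C1)C(C)=CC(=O)[C@H](O)[C@H]2C
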